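Compounds are numbered 1 to 14 in the order in which they appear in the steps; the full list follows the steps.

## Analysis of the target

- Target 14 is a biphenyl of two identical 1,3,4,5-tetrasubstituted benzene rings. Each ring is numbered C1 (bearing the 2-carboxyethyl chain C7 to C9), C2 (H), C3 (OMe), C4 (OH), C5 (biaryl carbon) and C6 (H), with primes for ring B.
- There is no stereocentre. The C5–C5' axis is flanked only by two hydroxyls and two hydrogens, so it rotates freely and no stereochemical element needs control.
- The sensitive parts are the electron-rich 2,2'-biphenol, which is easily oxidised or halogenated, and the two carboxylic acids, which do not tolerate organometallic reagents.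
- The difficulty is regiochemistry and compatibility, not size. The biaryl bond lies ortho to an oxygen on both rings, each ring has a fixed pattern of four substituents, and the acids must stay masked until the skeleton is complete.
- The strategy rests on ring B, where C3', C4' and C5' carry OMe, OH and aryl in unbroken sequence. This is the pattern left when a carbon nucleophile adds to the far carbon of a 3-methoxyaryne and an oxygen electrophile then quenches the carbanion next to the methoxy group.
- Ring A can be that nucleophile because its C4 oxygen, as an acetal-type ether, directs metalation to C5.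
- The twofold symmetry of 14 is deliberately not used in the bond construction. This costs a second short fragment synthesis but places the biaryl bond and the last ring oxygen in one operation.

## Retrosynthetic reasoning

**14 back to 13.** The carboxyl groups at C9 and C9' are the only functions of 14 that cannot pass through organolithium chemistry, so they are taken back to the aldehyde level in dialdehyde 13. No skeletal bond is cut. The forward reaction must oxidise two aliphatic aldehydes without touching a free, electron-rich biphenol, which points to a buffered chlorite oxidation with a scavenger for the hypochlorite it releases.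

**13 back to 12.** Dialdehyde 13 is unmasked from 12, in which both aldehydes are dioxolanes and the C4 oxygen of ring A is a methoxymethyl ether. All three groups are acetals and fall together in aqueous acid, so protection costs a single step at the end. The C4' hydroxyl is already free in 12 because it is created in the key step.

**12 back to 4 and 6.** Two bonds of 12 are cut together, the biaryl bond C5–C5' and the C4'–O bond.
- Ring B becomes the 3-methoxyaryne 9, whose triple bond spans C4' and C5'. Ring A becomes aryllithium 7.
- Aryne 9 traces to fluoroarene 6 through its lithio derivative 8, and 7 traces to arene 4 by directed lithiation.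
- The cut is made here because the contiguous OMe/OH/aryl triad of ring B is the signature of nucleophile-then-electrophile addition to such an aryne. A cross-coupling would instead need a halogen and a metal installed at two oxygen-flanked carbons.
- The gain is that the most crowded bond and the last oxygen are formed in one flask from two fragments that carry nothing at the coupling carbons except H and F.
- The forward reaction must make 7 attack C5' and not C4', make 7 and not 8 the nucleophile, and capture the resulting 2-lithiobiaryl 10 by an oxygen electrophile by way of borate 11.

**4 back to 2 and 3; 6 back to 5 and 3.** In both fragments the aryl–alkyl bond C1–C7 (C1'–C7') is cut, giving aryl bromides 2 and 5 and one common organozinc reagent 3. Reagent 3 brings C7 to C9 with C9 already a protected aldehyde. Cutting at the ring rather than inside the chain avoids an olefination and hydrogenation pair in each series and reaches each fragment in one carbon–carbon bond-forming step. The forward reaction is an sp2–sp3 cross-coupling that must leave the C–F bond of 5 and the acetals untouched.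

**2 back to 1.** The methoxymethyl ether of 2 is taken back to phenol 1. The group is chosen for what it does later: it masks the acidic hydroxyl during the zinc and lithium steps, it is the strongest ortho-director on ring A so that 4 is metalated at C5, and it leaves in the same acid step as the dioxolanes.

## Alternatives that were turned down

**Alternative 1:** Both benzene rings are dismantled.
- Disconnection: each ring is traced to one molecule of methyl 3-bromo-2-oxo-2H-pyran-5-carboxylate A1, which supplies C1, C2, C3 and C6 together with the future C7 as its ester carbon. C4 and C5 come from one ketene acetal terminus of 1,1,4,4-tetrakis(trimethylsilyloxy)buta-1,3-diene A2, whose central single bond becomes the biaryl bond.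
- Forward key step: two inverse-demand Diels–Alder additions, each followed by decarboxylative cycloreversion and elimination of silanol, would give dimethyl 5,5'-dibromo-6,6'-dihydroxybiphenyl-3,3'-dicarboxylate A3.
- For it: the hindered biaryl bond is never made, because it is already present in A2. Both phenolic oxygens arrive with the rings, and every event acts on both halves at once.
- Against it, in the key step: A2 is itself an electron-rich conjugated diene and may react as a four-carbon unit or oligomerise. The second cycloaddition must occur at a ketene acetal that has become aryl-substituted and hindered. The regiochemistry (C6 of the pyranone to the central carbon) must hold twice.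
- Against it, after the key step: A3 is far from 14. Bromine must be exchanged for methoxy next to a free phenol on both rings, and each ester must be reduced, extended by two carbons, hydrogenated and hydrolysed.
- Comparison: this alternative is stronger in its use of symmetry and in ring-forming convergence. The chosen route offers a key step of an established reaction type, a chain that arrives with the correct carbon count and oxidation level, and two steps after the key step where this alternative needs about five.

**Alternative 2:** The aryl–chain bonds C1–C7 and C1'–C7' are cut.
- Disconnection: the target is led back to the bis(allyl ether) 2,2'-bis(allyloxy)-3,3'-dimethoxybiphenyl A4.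
- Forward key step: on strong heating each allyl group would shift by a [3,3] rearrangement to a blocked ortho carbon. Since no tautomerisation is possible there, a second [3,3] shift carries it to the para carbon, giving 5,5'-diallyl-3,3'-dimethoxybiphenyl-2,2'-diol A5 after enolisation.
- For it: the reaction needs no reagent, both ortho positions are blocked so delivery to C1 is enforced, and each step does double duty on a symmetric substrate.
- Against it: the key step does not address the difficult bond. C5–C5' must already exist in A4, so the biaryl problem is moved to an earlier coupling of a guaiacol unit whose para position is free and competes.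
- Against it: the chain arrives as a terminal alkene. Reaching the acid needs phenol protection, anti-Markovnikov hydration, oxidation and deprotection.
- Against it: the ortho dienone that bears the methoxy group can branch at high temperature. A5 is also formally the oxidative dimer of its own monomeric half, so the rearrangement reaches by a detour what a phenol coupling would address directly.
- Comparison: this alternative is at least as strong in operational simplicity of the key step and in use of symmetry. The chosen strategy offers a key step that itself creates the biaryl bond and the C4' oxygen, a chain already at the aldehyde level, and a similar or lower step count.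

**Alternative 3:** The bonds C7–C8 and C7'–C8' are cut.
- Disconnection: C8, C9 and one extra carboxyl come from a malonate ester. The benzylic carbons are held as aminomethyl groups in 5,5'-bis[(dimethylamino)methyl]-3,3'-dimethoxybiphenyl-2,2'-diol A6.
- Forward key step: heating A6 with base and excess malonate would expel the amine from each ring to give a para-quinone methide. The malonate anion adds at the exocyclic carbon, giving tetramethyl 2,2'-[(6,6'-dihydroxy-5,5'-dimethoxybiphenyl-3,3'-diyl)bis(methylene)]dimalonate A7. Saponification and decarboxylation would then give 14.
- For it: C9 arrives at the acid level, so no oxidation is needed in the presence of free phenols. The endgame is hydrolysis only, and A6 follows from the parent biphenol by aminomethylation at its one free activated position.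
- Against it: the biaryl bond must again pre-exist. Thermal loss of an amine from a para-hydroxybenzylamine is slow without quaternisation. The monoalkylated malonate stays acidic and, with two electrophilic sites per molecule, can bridge to oligomers unless the malonate is in large excess. The biphenolate in hot base is prone to self-condensation and oxidation.
- Comparison: this alternative is the stronger one in step count and in the endgame, and that should be acknowledged. In its place the chosen strategy offers a key step that forms the biaryl bond with defined regiochemistry instead of presupposing it. Its rings are built as separate fragments, so unsymmetrical or singly labelled analogues follow from the same sequence. It also avoids generating a quinone methide twice on one molecule.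

Key step: step 4

Assumption: organozinc reagent 3 is used as the commercially supplied 0.5 M solution in THF, and the same reagent serves steps 2 and 3.

## Route

Step 1
Reactants: 1 4-bromo-2-methoxyphenol
Product: 2 4-bromo-2-methoxy-1-(methoxymethoxy)benzene
Conditions: MOMCl, i-Pr2NEt, CH2Cl2, 0 °C to rt
Reagents that add atoms: chloromethyl methyl ether, COCCl
Why: Williamson-type O-alkylation of the phenol with a reactive α-chloro ether under amine base; the methoxymethyl ether protects the hydroxyl through the zinc and lithium steps and later serves as the ortho-directing group.

Step 2
Reactants: 2 4-bromo-2-methoxy-1-(methoxymethoxy)benzene; 3 [2-(1,3-dioxolan-2-yl)ethyl]zinc bromide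
Product: 4 2-{2-[3-methoxy-4-(methoxymethoxy)phenyl]ethyl}-1,3-dioxolane
Conditions: 3 (1.5 equiv), Pd(OAc)2 (2 mol%), SPhos (4 mol%), THF, 50 °C
Reagents that add atoms: none
Why: Negishi sp2–sp3 cross-coupling: the aryl bromide adds oxidatively to zerovalent palladium formed from Pd(OAc)2 and SPhos, the primary alkylzinc bromide transmetalates, and the bulky biarylphosphine makes reductive elimination faster than β-hydride elimination; the methoxymethyl ether and the dioxolane are inert to the organozinc.

Step 3
Reactants: 5 1-bromo-3-fluoro-5-methoxybenzene; 3 [2-(1,3-dioxolan-2-yl)ethyl]zinc bromide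
Product: 6 2-[2-(3-fluoro-5-methoxyphenyl)ethyl]-1,3-dioxolane
Conditions: 3 (1.5 equiv), Pd(OAc)2 (2 mol%), SPhos (4 mol%), THF, 50 °C
Reagents that add atoms: none
Why: The same Negishi coupling on a more electron-poor bromide, which should undergo oxidative addition more easily; the C–F bond does not react with zerovalent palladium under these conditions and is kept as the leaving group for aryne formation.

Step 4
Reactants: 4 2-{2-[3-methoxy-4-(methoxymethoxy)phenyl]ethyl}-1,3-dioxolane; 6 2-[2-(3-fluoro-5-methoxyphenyl)ethyl]-1,3-dioxolane
Product: 12 5,5'-bis[2-(1,3-dioxolan-2-yl)ethyl]-3,3'-dimethoxy-2'-(methoxymethoxy)biphenyl-2-ol, via aryllithium of ring A 7 (not isolated), via lithiated fluoroarene 8 (not isolated), via 3-methoxyaryne 9 (not isolated), via 2-lithiobiaryl 10 (not isolated), via lithium aryltrimethoxyborate 11 (not isolated)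
Conditions: 4 (2.5 equiv), n-BuLi, TMEDA, THF, 0 °C (gives 7); separately 6, n-BuLi, THF, -78 °C (gives 8); 8 added slowly to 7 at -30 °C, then 0 °C; B(OMe)3, -78 °C to rt; aq NaOH, 30% H2O2, 0 °C
Reagents that add atoms: hydrogen peroxide, OO
Why: Directed ortho-lithiation of 4 at the only position next to the methoxymethoxy group gives 7, and in a second flask 6 is lithiated at its most acidic C–H, the one flanked by F and OMe, to give 8. When 8 meets the excess of 7 above about -40 °C it expels LiF and forms aryne 9 with the triple bond across C4' and C5'. Aryllithium 7 adds to C5', the aryne carbon remote from the methoxy group, because the inductively withdrawing OMe distorts the aryne and stabilises the carbanion developing at C4' beside it; this forms the C5–C5' bond and gives 10. Lithiobiaryl 10 is captured by B(OMe)3 as borate 11, and alkaline H2O2 triggers 1,2-migration of the aryl group from boron to oxygen, which forms the C4'–O bond at the same carbon and gives 12 on hydrolysis. The closest known reaction type is the addition of aryllithium or aryl Grignard reagents to arynes made from ortho-metalated haloarenes with electrophilic trapping of the 2-metalated biaryl, joined here to routine borylation and oxidation. No ring closes and no stereocentre is formed. Two selectivities are needed: regioselective attack at C5', secured by the C3' methoxy group, and cross-addition in preference to self-addition of 8 to 9, secured by the 2.5-fold excess of 7, by slow release of 9 through inverse addition, and by using slightly less n-BuLi than 4 so that no free alkyllithium remains. The dioxolanes and the methoxymethyl ether are inert to the aryllithiums and to basic peroxide, and the surplus of 7 is oxidised to a phenol that is removed by chromatography.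

Step 5
Reactants: 12 5,5'-bis[2-(1,3-dioxolan-2-yl)ethyl]-3,3'-dimethoxy-2'-(methoxymethoxy)biphenyl-2-ol
Product: 13 3,3'-(6,6'-dihydroxy-5,5'-dimethoxybiphenyl-3,3'-diyl)dipropanal
Conditions: 3 M aq HCl, THF, 40 °C
Reagents that add atoms: water, O
Why: Acid-catalysed hydrolysis of three acetal-type groups in one operation: each dioxolane opens to an oxocarbenium ion that water captures, and the aryl methoxymethyl ether fragments to the phenol. THF and water, not an alcohol, are used so that the aldehydes are not re-acetalised, and all positions ortho and para to the phenolic oxygens are substituted, which limits capture of the released formaldehyde.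

Step 6
Reactants: 13 3,3'-(6,6'-dihydroxy-5,5'-dimethoxybiphenyl-3,3'-diyl)dipropanal
Product: 14 3,3'-(6,6'-dihydroxy-5,5'-dimethoxybiphenyl-3,3'-diyl)dipropanoic acid
Conditions: NaClO2, NaH2PO4, 2-methyl-2-butene, t-BuOH/H2O, 0 °C to rt
Reagents that add atoms: sodium chlorite, [Na+].[O-]Cl=O
Why: Pinnick oxidation: chlorous acid adds to each aldehyde and fragments to the carboxylic acid and hypochlorous acid, which 2-methyl-2-butene removes before it can chlorinate the rings. At the buffered pH the phenols are not ionised and are poor substrates for the oxidant, and this type of oxidation is established for guaiacol-type hydroxy aldehydes.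

## Compound list

1 | 4-bromo-2-methoxyphenol | COc1cc(Br)ccc1O | starting material
2 | 4-bromo-2-methoxy-1-(methoxymethoxy)benzene | COCOc1ccc(Br)cc1OC | intermediate
3 | [2-(1,3-dioxolan-2-yl)ethyl]zinc bromide | Br[Zn]CCC1OCCO1 | starting material
4 | 2-{2-[3-methoxy-4-(methoxymethoxy)phenyl]ethyl}-1,3-dioxolane | COCOc1ccc(CCC2OCCO2)cc1OC | intermediate
5 | 1-bromo-3-fluoro-5-methoxybenzene | COc1cc(F)cc(Br)c1 | starting material
6 | 2-[2-(3-fluoro-5-methoxyphenyl)ethyl]-1,3-dioxolane (fragment 2) | COc1cc(F)cc(CCC2OCCO2)c1 | intermediate
7 | {5-[2-(1,3-dioxolan-2-yl)ethyl]-3-methoxy-2-(methoxymethoxy)phenyl}lithium (fragment 1, not isolated) | [Li]c1cc(CCC2OCCO2)cc(OC)c1OCOC | intermediate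
8 | {4-[2-(1,3-dioxolan-2-yl)ethyl]-2-fluoro-6-methoxyphenyl}lithium (not isolated) | [Li]c1c(F)cc(CCC2OCCO2)cc1OC | intermediate
9 | 2-[2-(3,4-didehydro-5-methoxyphenyl)ethyl]-1,3-dioxolane (3-methoxyaryne, not isolated) | COC1=CC(CCC2OCCO2)=CC#C1 | intermediate
10 | {5,5'-bis[2-(1,3-dioxolan-2-yl)ethyl]-3,3'-dimethoxy-2'-(methoxymethoxy)biphenyl-2-yl}lithium (not isolated) | [Li]c1c(OC)cc(CCC2OCCO2)cc1-c1cc(CCC2OCCO2)cc(OC)c1OCOC | intermediate
11 | lithium {5,5'-bis[2-(1,3-dioxolan-2-yl)ethyl]-3,3'-dimethoxy-2'-(methoxymethoxy)biphenyl-2-yl}trimethoxyborate (not isolated) | [Li+].CO[B-](OC)(OC)c1c(OC)cc(CCC2OCCO2)cc1-c1cc(CCC2OCCO2)cc(OC)c1OCOC | intermediate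
12 | 5,5'-bis[2-(1,3-dioxolan-2-yl)ethyl]-3,3'-dimethoxy-2'-(methoxymethoxy)biphenyl-2-ol | COCOc1c(OC)cc(CCC2OCCO2)cc1-c1cc(CCC2OCCO2)cc(OC)c1O | intermediate
13 | 3,3'-(6,6'-dihydroxy-5,5'-dimethoxybiphenyl-3,3'-diyl)dipropanal | COc1cc(CCC=O)cc(-c2cc(CCC=O)cc(OC)c2O)c1O | intermediate
14 | 3,3'-(6,6'-dihydroxy-5,5'-dimethoxybiphenyl-3,3'-diyl)dipropanoic acid | COc1cc(CCC(=O)O)cc(-c2cc(CCC(=O)O)cc(OC)c2O)c1O | target

## Step count and least certain steps

Total step count: 6. Longest linear sequence: 5 steps (steps 1, 2, 4, 5 and 6; step 3 is the one-step branch to fragment 2).

**Step 4 (key step).**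
- The most likely failure is loss of the aryne to other nucleophiles: 8 may add to 9 in place of 7, and the adduct may add to further 9, if the aryne is released faster than 7 can intercept it.
- Residual n-BuLi could add to 9, and incomplete borylation of the doubly ortho-substituted carbanion 10 would end in protonation.
- Lithiation of 4 can be verified by a deuterium quench before 6 is committed.
- Fallback: the aryne is given up and the symmetry of the target is used. Setting out from 4, lithiation to 7 as above and oxidative homocoupling with anhydrous CuCl2 (THF, -78 °C to rt) should give 5,5'-bis[2-(1,3-dioxolan-2-yl)ethyl]-3,3'-dimethoxy-2,2'-bis(methoxymethoxy)biphenyl F1. Under the conditions of step 5, F1 loses both methoxymethyl groups and both dioxolanes and comes back to the route at 13.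

**Step 5.**
- The liberated 3-arylpropanal units may condense under acid, by aldol reaction or by attack on the activated ring positions C2 and C6, before the slower cleavage of the aryl methoxymethyl ether is complete. The released formaldehyde may also be captured by the ring.
- Fallback: the order of events is changed so that free aldehydes never meet strong acid. Setting out from 12, the dioxolanes alone are hydrolysed with pyridinium p-toluenesulfonate in acetone/H2O at reflux to give 3,3'-[6-hydroxy-5,5'-dimethoxy-6'-(methoxymethoxy)biphenyl-3,3'-diyl]dipropanal F2. Chlorite oxidation as in step 6 gives 3,3'-[6-hydroxy-5,5'-dimethoxy-6'-(methoxymethoxy)biphenyl-3,3'-diyl]dipropanoic acid F3. Only then is the methoxymethyl ether removed with aqueous HCl in THF, which comes back to the route at 14. Any early loss of the ether is harmless because both series converge on 14.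

**Step 6.**
- Ring chlorination or oxidation of the free biphenol may occur if hypochlorous acid or chlorine dioxide escapes the scavenger.
- Fallback: the phenols are masked during the oxidation. Setting out from 13, acetylation (Ac2O, pyridine, 0 °C) gives 3,3'-dimethoxy-5,5'-bis(3-oxopropyl)biphenyl-2,2'-diyl diacetate F4. Chlorite oxidation gives 3,3'-[6,6'-bis(acetyloxy)-5,5'-dimethoxybiphenyl-3,3'-diyl]dipropanoic acid F5. LiOH in THF/H2O followed by acidification with HCl removes the acetates and comes back to the route at 14.

**Step 2.**
- Oxidative addition into the electron-rich bromide 2 may be slow, leaving time for protodemetalation of 3 and reduction or homocoupling of the arene. Step 3 uses a more reactive bromide and is less exposed.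
- Fallback: the chain is built by olefination in place of cross-coupling. Setting out from 2, bromine–lithium exchange (n-BuLi, THF, -78 °C) gives [3-methoxy-4-(methoxymethoxy)phenyl]lithium F6, which DMF formylates to 3-methoxy-4-(methoxymethoxy)benzaldehyde F7. Wittig olefination with (1,3-dioxolan-2-ylmethylidene)triphenylphosphorane F8, made in the flask from (1,3-dioxolan-2-ylmethyl)triphenylphosphonium bromide and t-BuOK in THF, gives 2-{2-[3-methoxy-4-(methoxymethoxy)phenyl]ethenyl}-1,3-dioxolane F9 as an E/Z mixture. Hydrogenation (H2, Pd/C, EtOAc, trace Et3N) comes back to the route at 4.

## Further compounds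

F1 | step 4 | 5,5'-bis[2-(1,3-dioxolan-2-yl)ethyl]-3,3'-dimethoxy-2,2'-bis(methoxymethoxy)biphenyl | COCOc1c(OC)cc(CCC2OCCO2)cc1-c1cc(CCC2OCCO2)cc(OC)c1OCOC
F2 | step 5 | 3,3'-[6-hydroxy-5,5'-dimethoxy-6'-(methoxymethoxy)biphenyl-3,3'-diyl]dipropanal | COCOc1c(OC)cc(CCC=O)cc1-c1cc(CCC=O)cc(OC)c1O
F3 | step 5 | 3,3'-[6-hydroxy-5,5'-dimethoxy-6'-(methoxymethoxy)biphenyl-3,3'-diyl]dipropanoic acid | COCOc1c(OC)cc(CCC(=O)O)cc1-c1cc(CCC(=O)O)cc(OC)c1O
F4 | step 6 | 3,3'-dimethoxy-5,5'-bis(3-oxopropyl)biphenyl-2,2'-diyl diacetate | CC(=O)Oc1c(OC)cc(CCC=O)cc1-c1cc(CCC=O)cc(OC)c1OC(C)=O
F5 | step 6 | 3,3'-[6,6'-bis(acetyloxy)-5,5'-dimethoxybiphenyl-3,3'-diyl]dipropanoic acid | CC(=O)Oc1c(OC)cc(CCC(=O)O)cc1-c1cc(CCC(=O)O)cc(OC)c1OC(C)=O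
F6 | step 2 | [3-methoxy-4-(methoxymethoxy)phenyl]lithium | [Li]c1ccc(OCOC)c(OC)c1
F7 | step 2 | 3-methoxy-4-(methoxymethoxy)benzaldehyde | COCOc1ccc(C=O)cc1OC
F8 | step 2 | (1,3-dioxolan-2-ylmethylidene)triphenylphosphorane | C1COC(C=P(c2ccccc2)(c2ccccc2)c2ccccc2)O1
F9 | step 2 | 2-{2-[3-methoxy-4-(methoxymethoxy)phenyl]ethenyl}-1,3-dioxolane (E/Z mixture) | COCOc1ccc(C=CC2OCCO2)cc1OC
A1 | alternative 1 | methyl 3-bromo-2-oxo-2H-pyran-5-carboxylate | COC(=O)C1=COC(=O)C(Br)=C1
A2 | alternative 1 | 1,1,4,4-tetrakis(trimethylsilyloxy)buta-1,3-diene | C[Si](C)(C)OC(O[Si](C)(C)C)=CC=C(O[Si](C)(C)C)O[Si](C)(C)C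
A3 | alternative 1 | dimethyl 5,5'-dibromo-6,6'-dihydroxybiphenyl-3,3'-dicarboxylate | COC(=O)c1cc(Br)c(O)c(-c2cc(C(=O)OC)cc(Br)c2O)c1
A4 | alternative 2 | 2,2'-bis(allyloxy)-3,3'-dimethoxybiphenyl | C=CCOc1c(OC)cccc1-c1cccc(OC)c1OCC=C
A5 | alternative 2 | 5,5'-diallyl-3,3'-dimethoxybiphenyl-2,2'-diol | C=CCc1cc(OC)c(O)c(-c2cc(CC=C)cc(OC)c2O)c1
A6 | alternative 3 | 5,5'-bis[(dimethylamino)methyl]-3,3'-dimethoxybiphenyl-2,2'-diol | CN(C)Cc1cc(OC)c(O)c(-c2cc(CN(C)C)cc(OC)c2O)c1
A7 | alternative 3 | tetramethyl 2,2'-[(6,6'-dihydroxy-5,5'-dimethoxybiphenyl-3,3'-diyl)bis(methylene)]dimalonate | COC(=O)C(Cc1cc(OC)c(O)c(-c2cc(CC(C(=O)OC)C(=O)OC)cc(OC)c2O)c1)C(=O)OC
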